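**Retrosynthetic overview**
1. Scirpusin A ⇐ its pentamethyl ether with the C6 phenol free, by cleavage of the five aryl methyl ethers (last step).
2. That dihydrobenzofuranol ⇐ an open-chain 4-(1,2-diaryl-2-hydroxyethyl)-3-styrylphenol by forming O1–C7a. C7a is meta to the C6 phenol and ortho to C3a, so oxidising the phenol at its para carbon C3a makes C7a the β-carbon of a cyclohexadienone within 5-exo reach of the C2 hydroxyl; loss of methanol across C3a/C7a then restores the A ring.
3. The open-chain phenol ⇐ a racemic 1,2,2-triarylethanone by asymmetric transfer hydrogenation with dynamic kinetic resolution (sets C2 and C3), then desilylation.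
4. The triaryl ketone ⇐ deoxybenzoin + ortho-bromostilbene (C3–C3a bond, Pd α-arylation); deoxybenzoin ⇐ 3',4'-dimethoxyacetophenone + 1-bromo-3,5-dimethoxybenzene; bromostilbene ⇐ 2-bromo-5-hydroxybenzaldehyde + benzylphosphonate.
5. Ring order: all benzene rings are bought; the dihydrofuran ring is the only ring formed, in the key step.

Key step: step 7

Remark on the chemistry: the methoxy-bearing carbon of the dienone and the ring-fusion carbons of its oxa-Michael adduct are transient stereocentres formed as epimer mixtures that converge on one product, so their SMILES leave these centres undefined; the diaryl-bearing carbon is formally R in these two intermediates only because its ring neighbour gains an oxygen, not because it inverts.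

**Step 1**
Reactants: 1 2-bromo-5-hydroxybenzaldehyde
Product: 2 2-bromo-5-[(triisopropylsilyl)oxy]benzaldehyde
Conditions: TIPSCl, imidazole, DMF, rt
Reagents that add atoms: triisopropylsilyl chloride, CC(C)[Si](Cl)(C(C)C)C(C)C
Why: Imidazole-promoted O-silylation of a phenol, the bulky silyl ether being chosen because it should survive the carbanion and phosphate bases of steps 2 and 4 and is later removed by fluoride without touching methyl ethers.

**Step 2**
Reactants: 2 2-bromo-5-[(triisopropylsilyl)oxy]benzaldehyde; 3 diethyl [(4-methoxyphenyl)methyl]phosphonate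
Product: 4 {4-bromo-3-[(E)-2-(4-methoxyphenyl)ethenyl]phenoxy}tri(propan-2-yl)silane
Conditions: NaH, 15-crown-5 (cat.), THF, 0 °C → rt
Reagents that add atoms: none
Why: Horner–Wadsworth–Emmons olefination of an aryl aldehyde with a benzylphosphonate carbanion, which should give the (E)-stilbene through the favoured anti pathway while the aryl bromide and silyl ether stay inert.

**Step 3**
Reactants: 5 1-(3,4-dimethoxyphenyl)ethan-1-one; 6 1-bromo-3,5-dimethoxybenzene
Product: 7 1-(3,4-dimethoxyphenyl)-2-(3,5-dimethoxyphenyl)ethan-1-one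
Conditions: Pd2(dba)3 (cat.), Xantphos, NaOt-Bu, THF, 70 °C
Reagents that add atoms: none
Why: Palladium-catalysed α-arylation of a methyl ketone enolate with an aryl bromide, which under wide-bite-angle bisphosphine conditions should stop at monoarylation because the more hindered deoxybenzoin enolate couples more slowly; it is preferred to a Friedel–Crafts acylation, in which the 3,5-dimethoxyphenyl ring would compete as nucleophile.

**Step 4**
Reactants: 7 1-(3,4-dimethoxyphenyl)-2-(3,5-dimethoxyphenyl)ethan-1-one; 4 {4-bromo-3-[(E)-2-(4-methoxyphenyl)ethenyl]phenoxy}tri(propan-2-yl)silane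
Product: 8 rac-1-(3,4-dimethoxyphenyl)-2-(3,5-dimethoxyphenyl)-2-{2-[(E)-2-(4-methoxyphenyl)ethenyl]-4-[(triisopropylsilyl)oxy]phenyl}ethan-1-one
Conditions: Pd(OAc)2 (cat.), XPhos, K3PO4, toluene, 100 °C
Reagents that add atoms: none
Why: Palladium-catalysed α-arylation of a deoxybenzoin enolate with an ortho-substituted aryl bromide, a known entry to 1,2,2-triarylethanones, in which the bulky biarylphosphine should speed reductive elimination at the congested carbon and the mild phosphate base suffices for this acidic ketone and spares the silyl ether; the new α-centre forms racemic and stays labile.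

**Step 5**
Reactants: 8 rac-1-(3,4-dimethoxyphenyl)-2-(3,5-dimethoxyphenyl)-2-{2-[(E)-2-(4-methoxyphenyl)ethenyl]-4-[(triisopropylsilyl)oxy]phenyl}ethan-1-one
Product: 9 (1S,2S)-1-(3,4-dimethoxyphenyl)-2-(3,5-dimethoxyphenyl)-2-{2-[(E)-2-(4-methoxyphenyl)ethenyl]-4-[(triisopropylsilyl)oxy]phenyl}ethan-1-ol
Conditions: RuCl[(S,S)-TsDPEN](p-cymene) (cat.), HCO2H/Et3N (1:2), DMF, 40 °C
Reagents that add atoms: none
Why: Noyori–Ikariya asymmetric transfer hydrogenation with dynamic kinetic resolution: the doubly benzylic α-proton epimerises under the amine-rich formate medium, the (S,S)-catalyst should deliver hydride to the aryl ketone in the sense that gives the (S)-carbinol (as for acetophenone), and a Felkin–Anh transition state with the bulkier ortho-substituted A ring anti to the hydride should select the ketone epimer leading to the (S) diaryl-bearing carbon, while the stilbene is not reduced.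

**Step 6**
Reactants: 9 (1S,2S)-1-(3,4-dimethoxyphenyl)-2-(3,5-dimethoxyphenyl)-2-{2-[(E)-2-(4-methoxyphenyl)ethenyl]-4-[(triisopropylsilyl)oxy]phenyl}ethan-1-ol
Product: 10 4-[(1S,2S)-2-(3,4-dimethoxyphenyl)-1-(3,5-dimethoxyphenyl)-2-hydroxyethyl]-3-[(E)-4-methoxystyryl]phenol
Conditions: TBAF, AcOH, THF, 0 °C
Reagents that add atoms: none
Why: Fluoride-driven cleavage of the aryl silyl ether, buffered with acetic acid so that the electron-rich phenolate is protonated at once; neither the carbinol nor either stereocentre is touched.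

**Step 7**
Reactants: 10 4-[(1S,2S)-2-(3,4-dimethoxyphenyl)-1-(3,5-dimethoxyphenyl)-2-hydroxyethyl]-3-[(E)-4-methoxystyryl]phenol
Product: 13 (2S,3S)-2-(3,4-dimethoxyphenyl)-3-(3,5-dimethoxyphenyl)-4-[(E)-4-methoxystyryl]-2,3-dihydrobenzofuran-6-ol, via 4-methoxycyclohexadienone 11 (not isolated), via cis-fused methoxy enone 12 (not isolated)
Conditions: PhI(OAc)2, MeOH, 0 °C; evaporate; CSA (cat.), CH2Cl2, 0 °C → rt
Reagents that add atoms: none
Why: Proposed new method: ligand exchange of the free phenol on iodine(III) and loss of iodobenzene should give a phenoxenium-type species that methanol captures at the alkyl-bearing para carbon C3a, the closest known reaction being the PhI(OAc)2/MeOH oxidation of 4-alkylphenols to 4-alkyl-4-methoxycyclohexa-2,5-dienones. Acid then activates dienone 11 so that the C2 hydroxyl adds to the β-carbon C7a in a 5-exo-trig oxa-Michael closure of the O1–C2–C3–C3a–C7a ring, as in the known cyclisation of 4-(2-hydroxyethyl)-para-quinols to rengyolone-type cis-fused hydrobenzofuranones. The dienol of adduct 12 is an ether of an arene hydrate, so protonation of the C3a methoxy group, ionisation to a cyclohexadienyl cation and loss of the C7a proton should give the C6 phenol directly; this eliminative rearomatisation is the untested part and is modelled on the acid-catalysed aromatisation of arene hydrates and of Michael adducts of para-quinol ethers. No stereocentre is created in 13: C3a and C7a are only transient, both C3a epimers converge, and C2 and C3 keep their configuration because no bond to them is broken, the trans arrangement being also the thermodynamically preferred one. The step needs oxidation of the single free phenol only (the other oxygens are methyl ethers, and methanol as solvent should outrun the electron-rich arenes and loss of the C3 proton), para- over ortho-capture by methanol (favoured by the alkyl group on C3a), and addition to C7a instead of C4, which is secured because C4 carries the styryl group, its adduct would hold two adjacent fully substituted carbons, forms reversibly and has no hydrogen to lose on aromatisation.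

**Step 8**
Reactants: 13 (2S,3S)-2-(3,4-dimethoxyphenyl)-3-(3,5-dimethoxyphenyl)-4-[(E)-4-methoxystyryl]-2,3-dihydrobenzofuran-6-ol
Product: 14 scirpusin A, 4-[(2S,3S)-3-(3,5-dihydroxyphenyl)-6-hydroxy-4-[(E)-2-(4-hydroxyphenyl)ethenyl]-2,3-dihydro-1-benzofuran-2-yl]benzene-1,2-diol
Conditions: BCl3 (excess), n-Bu4NI, CH2Cl2, −78 → 0 °C; ice-water
Reagents that add atoms: none
Why: Lewis acid-assisted SN2 dealkylation of aryl methyl ethers, in which BCl3 coordinates each ether oxygen and iodide removes the methyl group as iodomethane at or below 0 °C; this combination is chosen over BBr3 because the benzylic C2–O1 bond and the stilbene are acid-sensitive, and any reversible opening at C2–O1 should reclose to the thermodynamically preferred trans isomer dictated by the fixed C3 centre.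

**Compound list**
1 | 2-bromo-5-hydroxybenzaldehyde | O=Cc1cc(O)ccc1Br | starting material
2 | 2-bromo-5-[(triisopropylsilyl)oxy]benzaldehyde | O=Cc1cc(O[Si](C(C)C)(C(C)C)C(C)C)ccc1Br | intermediate
3 | diethyl [(4-methoxyphenyl)methyl]phosphonate | CCOP(=O)(Cc1ccc(OC)cc1)OCC | starting material
4 | {4-bromo-3-[(E)-2-(4-methoxyphenyl)ethenyl]phenoxy}tri(propan-2-yl)silane | COc1ccc(/C=C/c2cc(O[Si](C(C)C)(C(C)C)C(C)C)ccc2Br)cc1 | intermediate
5 | 1-(3,4-dimethoxyphenyl)ethan-1-one (3',4'-dimethoxyacetophenone) | CC(=O)c1ccc(OC)c(OC)c1 | starting material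
6 | 1-bromo-3,5-dimethoxybenzene | COc1cc(Br)cc(OC)c1 | starting material
7 | 1-(3,4-dimethoxyphenyl)-2-(3,5-dimethoxyphenyl)ethan-1-one | COc1cc(CC(=O)c2ccc(OC)c(OC)c2)cc(OC)c1 | intermediate
8 | rac-1-(3,4-dimethoxyphenyl)-2-(3,5-dimethoxyphenyl)-2-{2-[(E)-2-(4-methoxyphenyl)ethenyl]-4-[(triisopropylsilyl)oxy]phenyl}ethan-1-one (α-centre racemic and labile) | COc1ccc(/C=C/c2cc(O[Si](C(C)C)(C(C)C)C(C)C)ccc2C(c2cc(OC)cc(OC)c2)C(=O)c2ccc(OC)c(OC)c2)cc1 | intermediate
9 | (1S,2S)-1-(3,4-dimethoxyphenyl)-2-(3,5-dimethoxyphenyl)-2-{2-[(E)-2-(4-methoxyphenyl)ethenyl]-4-[(triisopropylsilyl)oxy]phenyl}ethan-1-ol | COc1ccc(/C=C/c2cc(O[Si](C(C)C)(C(C)C)C(C)C)ccc2[C@H](c2cc(OC)cc(OC)c2)[C@@H](c2ccc(OC)c(OC)c2)O)cc1 | intermediate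
10 | 4-[(1S,2S)-2-(3,4-dimethoxyphenyl)-1-(3,5-dimethoxyphenyl)-2-hydroxyethyl]-3-[(E)-4-methoxystyryl]phenol | COc1ccc(/C=C/c2cc(O)ccc2[C@H](c2cc(OC)cc(OC)c2)[C@@H](c2ccc(OC)c(OC)c2)O)cc1 | intermediate
11 | 4-[(1R,2S)-2-(3,4-dimethoxyphenyl)-1-(3,5-dimethoxyphenyl)-2-hydroxyethyl]-4-methoxy-3-[(E)-4-methoxystyryl]cyclohexa-2,5-dien-1-one (both C4 epimers; not isolated) | COc1ccc(/C=C/C2=CC(=O)C=CC2(OC)[C@H](c2cc(OC)cc(OC)c2)[C@@H](c2ccc(OC)c(OC)c2)O)cc1 | intermediate
12 | (2S,3R)-2-(3,4-dimethoxyphenyl)-3-(3,5-dimethoxyphenyl)-3a-methoxy-4-[(E)-4-methoxystyryl]-3,3a,7,7a-tetrahydro-1-benzofuran-6(2H)-one (cis-fused, both 3a/7a epimer pairs; not isolated) | COc1ccc(/C=C/C2=CC(=O)CC3C2(OC)[C@H](c2cc(OC)cc(OC)c2)[C@@H](c2ccc(OC)c(OC)c2)O3)cc1 | intermediate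
13 | (2S,3S)-2-(3,4-dimethoxyphenyl)-3-(3,5-dimethoxyphenyl)-4-[(E)-4-methoxystyryl]-2,3-dihydrobenzofuran-6-ol | COc1ccc(/C=C/c2cc(O)cc3c2[C@H](c2cc(OC)cc(OC)c2)[C@@H](c2ccc(OC)c(OC)c2)O3)cc1 | intermediate
14 | scirpusin A, (2S,3S)-trans | Oc1ccc(/C=C/c2cc(O)cc3c2[C@H](c2cc(O)cc(O)c2)[C@@H](c2ccc(O)c(O)c2)O3)cc1 | target

**Totals**
Total steps: 8. Longest linear sequence: 7 steps (steps 1, 2, 4, 5, 6, 7, 8 from compound 1).

**Steps most likely to fail**

Step 7 (the step carrying the new-method label). The oxidised phenol may lose the doubly benzylic C3 proton to a para-quinone methide, or be captured by the dimethoxyphenyl ring on C2 instead of by methanol. Under acid the methoxy dienone may also undergo a cationic 1,2-shift, or revert by retro-oxa-Michael faster than it loses methanol. The fallback uses known reaction types and removes the leaving group without a carbocation. It sets out from 10: oxidation with PhI(OAc)2 in MeCN/H2O at 0 °C should give the para-quinol 4-hydroxycyclohexa-2,5-dienone F1. This should close, on standing or with a trace of TsOH, in the rengyolone manner to the cis-fused 3a-hydroxy enone F2. In F2 the tertiary C3a hydroxyl and the C7a hydrogen are syn, so Burgess reagent (toluene, 50 °C) should effect a syn-elimination to the cyclohexa-2,4-dienone F3, which tautomerises to phenol 13, where the route is rejoined.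

Step 5. The catalyst may not discriminate the two α-aryl groups in the hydride-transfer transition state (poor diastereoselectivity). Epimerisation of the α-centre may be slower than reduction (kinetic instead of dynamic resolution), or the hindered ketone may reduce sluggishly. The fallback is substrate-controlled reduction followed by classical resolution, setting out from 8: NaBH4 (THF/MeOH, −20 °C) should give mainly the racemic Felkin alcohol F4. Acylation with (S)-2-methoxy-2-phenylacetic acid (EDC, DMAP, CH2Cl2) gives two diastereomeric esters separable on silica, the mandelate of the (1S,2S)-alcohol F5 and the mandelate of the (1R,2R)-alcohol F6. DIBAL-H (CH2Cl2, −78 °C) cleaves F5 to 9, where the route is rejoined.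

Step 4. Oxidative addition and transmetalation at the hindered, electron-rich ortho-styryl bromide may be slow, so that protodebromination, base-induced loss of the silyl group or Heck-type oligomerisation overtake C–C coupling at the already substituted α-carbon. The fallback reverses the order of bond formation so that the congested bond is made with the unhindered bromide. It sets out from 5 and 4: monoarylation of the methyl ketone (Pd(OAc)2, 2-dicyclohexylphosphino-2'-methylbiphenyl, K3PO4, toluene, 80 °C) should give the benzyl aryl ketone 1-(3,4-dimethoxyphenyl)-2-{2-[(E)-2-(4-methoxyphenyl)ethenyl]-4-[(triisopropylsilyl)oxy]phenyl}ethan-1-one F7. Its enolate is then arylated with 6 (Pd(OAc)2, XPhos, K3PO4, toluene, 100 °C) to give 8, where the route is rejoined.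

**Further compounds**
F1 | step 7 | 4-[(1R,2S)-2-(3,4-dimethoxyphenyl)-1-(3,5-dimethoxyphenyl)-2-hydroxyethyl]-4-hydroxy-3-[(E)-4-methoxystyryl]cyclohexa-2,5-dien-1-one (both C4 epimers) | COc1ccc(/C=C/C2=CC(=O)C=CC2(O)[C@H](c2cc(OC)cc(OC)c2)[C@@H](c2ccc(OC)c(OC)c2)O)cc1
F2 | step 7 | (2S,3R)-2-(3,4-dimethoxyphenyl)-3-(3,5-dimethoxyphenyl)-3a-hydroxy-4-[(E)-4-methoxystyryl]-3,3a,7,7a-tetrahydro-1-benzofuran-6(2H)-one (cis-fused) | COc1ccc(/C=C/C2=CC(=O)CC3C2(O)[C@H](c2cc(OC)cc(OC)c2)[C@@H](c2ccc(OC)c(OC)c2)O3)cc1
F3 | step 7 | (2S,3S)-2-(3,4-dimethoxyphenyl)-3-(3,5-dimethoxyphenyl)-4-[(E)-4-methoxystyryl]-2,3-dihydro-1-benzofuran-6(7H)-one (keto tautomer of 13) | COc1ccc(/C=C/C2=CC(=O)CC3=C2[C@H](c2cc(OC)cc(OC)c2)[C@@H](c2ccc(OC)c(OC)c2)O3)cc1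
F4 | step 5 | racemic (1S*,2S*) form of alcohol 9 (both enantiomers shown) | COc1ccc(/C=C/c2cc(O[Si](C(C)C)(C(C)C)C(C)C)ccc2[C@H](c2cc(OC)cc(OC)c2)[C@@H](c2ccc(OC)c(OC)c2)O)cc1.COc1ccc(/C=C/c2cc(O[Si](C(C)C)(C(C)C)C(C)C)ccc2[C@@H](c2cc(OC)cc(OC)c2)[C@H](c2ccc(OC)c(OC)c2)O)cc1
F5 | step 5 | (S)-2-methoxy-2-phenylacetate of (1S,2S)-alcohol 9 | COc1ccc(/C=C/c2cc(O[Si](C(C)C)(C(C)C)C(C)C)ccc2[C@H](c2cc(OC)cc(OC)c2)[C@@H](c2ccc(OC)c(OC)c2)OC(=O)[C@@H](OC)c2ccccc2)cc1
F6 | step 5 | (S)-2-methoxy-2-phenylacetate of the (1R,2R)-enantiomer of 9 | COc1ccc(/C=C/c2cc(O[Si](C(C)C)(C(C)C)C(C)C)ccc2[C@@H](c2cc(OC)cc(OC)c2)[C@H](c2ccc(OC)c(OC)c2)OC(=O)[C@@H](OC)c2ccccc2)cc1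
F7 | step 4 | 1-(3,4-dimethoxyphenyl)-2-{2-[(E)-2-(4-methoxyphenyl)ethenyl]-4-[(triisopropylsilyl)oxy]phenyl}ethan-1-one | COc1ccc(/C=C/c2cc(O[Si](C(C)C)(C(C)C)C(C)C)ccc2CC(=O)c2ccc(OC)c(OC)c2)cc1
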